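The route rests on cutting the bond between the side-chain ketone carbon (chain C1) and ring C3 of the dihydropyranone. The key step exploits the ring as a cyclic β-keto lactone: C3 lies between lactone carbonyl C2 and the enolic C4–OH, so a carbodiimide/DMAP coupling acylates O4 and then shifts the acyl group to C3. In one operation it unites the fully elaborated, protected C12 acid (all four chain stereocentres set) with (R)-6-methyldihydropyran-2,4-dione and creates the tricarbonyl array. The acid is assembled from (S)-2-methylbutanoic acid and (R)-β-citronellene by dianion allylation and cross-metathesis; the ring comes from ethyl (R)-3-hydroxybutanoate.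

Key step: step 10

Remark: the ring is written as the C4 enol of a 3-acylpyran-2,4-dione and the route delivers this tautomeric system. Chain atoms are numbered C1 (ketone carbon) to C12 (ethyl CH3); ring atoms are O1, C2 (lactone C=O), C3, C4 (enol), C5, C6 (methyl-bearing).

Step 1
Reactants: 1 (S)-2-methylbutanoic acid
Product: 3 tert-butyl (4S)-4-methyl-3-oxohexanoate, via acyl Meldrum's acid 2 (not isolated)
Conditions: Meldrum's acid, DCC, DMAP, CH2Cl2, 0 °C to rt; filter; then tBuOH, toluene, 90 °C
Reagents that add atoms: Meldrum's acid, CC1(C)OC(=O)CC(=O)O1; tert-butanol, CC(C)(C)O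
Why: The Meldrum's acid β-keto ester synthesis (carbodiimide C-acylation, then thermal fragmentation to an acylketene that tert-butanol traps) homologates the acid without strong base, so the α-stereocentre of 1 (later chain C10) should not epimerise.

Step 2
Reactants: 3 tert-butyl (4S)-4-methyl-3-oxohexanoate
Product: 4 tert-butyl (3S,4S)-3-hydroxy-4-methylhexanoate
Conditions: H2 (10 bar), RuCl2[(R)-BINAP] (0.5 mol %), MeOH, 50 °C
Reagents that add atoms: none
Why: In this Noyori asymmetric hydrogenation of a β-keto ester the chelated ketone is reduced under catalyst control, the (R)-BINAP ligand setting the new carbinol (later chain C9) as (3S), the same facial sense that gives (R)-3-hydroxybutanoate from acetoacetate, while the existing C4 centre is not enolised.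

Step 3
Reactants: 4 tert-butyl (3S,4S)-3-hydroxy-4-methylhexanoate
Product: 5 tert-butyl (2R,3R,4S)-2-allyl-3-hydroxy-4-methylhexanoate
Conditions: LiN(iPr)2 (2.2 equiv), THF, −78 to −20 °C; allyl bromide, DMPU, −78 to −10 °C; AcOH quench
Reagents that add atoms: allyl bromide, C=CCBr
Why: In this Fráter–Seebach alkylation the chelated lithium alkoxide–enolate is allylated on the face opposite the sec-butyl substituent of the carbinol carbon, which sets C2 (later chain C8) as (2R) with the 2,3-anti relationship.

Step 4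
Reactants: 5 tert-butyl (2R,3R,4S)-2-allyl-3-hydroxy-4-methylhexanoate
Product: 6 tert-butyl (2R,3R,4S)-2-allyl-4-methyl-3-[(triethylsilyl)oxy]hexanoate
Conditions: TESOTf (1.2 equiv), 2,6-lutidine, CH2Cl2, −78 °C
Reagents that add atoms: triethylsilyl trifluoromethanesulfonate, CC[Si](CC)(CC)OS(=O)(=O)C(F)(F)F
Why: Silylation of the hindered secondary alcohol with a silyl triflate and a hindered pyridine base masks the only hydroxyl before the carboxyl activation of step 10 and, like the tert-butyl ester, it comes off with acid in step 11.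

Step 5
Reactants: 7 (R)-β-citronellene [(3R)-3,7-dimethylocta-1,6-diene]
Product: 9 (R)-4-methylhex-5-enal, via epoxide 8 (not isolated)
Conditions: mCPBA (1.0 equiv), CH2Cl2, 0 °C; then H5IO6, THF/H2O, 0 °C to rt
Reagents that add atoms: 3-chloroperoxybenzoic acid, OOC(=O)c1cccc(Cl)c1
Why: Prilezhaev epoxidation is chemoselective for the electron-rich trisubstituted alkene over the vinyl group, and periodic acid then cleaves the epoxide through its diol (Malaprade-type glycol cleavage) to the aldehyde and acetone without touching the allylic stereocentre.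

Step 6
Reactants: 9 (R)-4-methylhex-5-enal
Product: 10 (R)-4-methylhex-5-enoic acid
Conditions: NaClO2, NaH2PO4, 2-methylbut-2-ene, tBuOH/H2O, rt
Reagents that add atoms: sodium chlorite, [Na+].[O-]Cl=O
Why: Pinnick oxidation converts the aldehyde into the acid while 2-methylbut-2-ene scavenges hypochlorous acid and so protects the vinyl group, and the stereocentre is γ to the carbonyl and cannot epimerise.

Step 7
Reactants: 6 tert-butyl (2R,3R,4S)-2-allyl-4-methyl-3-[(triethylsilyl)oxy]hexanoate; 10 (R)-4-methylhex-5-enoic acid (3 equiv)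
Product: 12 (4S,8R,9R,10S)-8-(tert-butoxycarbonyl)-4,10-dimethyl-9-[(triethylsilyl)oxy]dodecanoic acid, via alkene acid 11 (not isolated)
Conditions: second-generation Grubbs catalyst (5 mol %), 1,4-benzoquinone (10 mol %), CH2Cl2, 40 °C; then solvent exchange to EtOAc, PtO2, H2 (1 atm), rt
Reagents that add atoms: none
Why: Olefin cross-metathesis joins the unhindered allyl terminus of 6 with the slowly homodimerising, allylically branched vinyl group of 10 (ethene lost, benzoquinone suppressing ruthenium-hydride isomerisation), and hydrogenation over platinum, which is less prone to double-bond migration than palladium, then saturates the new alkene so that the allylic centre becomes chain C4 with its configuration kept.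

Step 8
Reactants: 13 ethyl (R)-3-hydroxybutanoate
Product: 14 tert-butyl (5R)-5-hydroxy-3-oxohexanoate
Conditions: LiN(iPr)2 and tert-butyl acetate (3.5 equiv each), THF, −78 °C; then 13, −78 to −20 °C; AcOH quench
Reagents that add atoms: tert-butyl acetate, CC(=O)OC(C)(C)C
Why: In this crossed Claisen condensation the excess lithium enolate of tert-butyl acetate first deprotonates the hydroxyl and then attacks the ethyl ester, and the product is held as its enolate so that no second addition occurs and the carbinol centre is untouched.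

Step 9
Reactants: 14 tert-butyl (5R)-5-hydroxy-3-oxohexanoate
Product: 15 (6R)-6-methyldihydro-2H-pyran-2,4(3H)-dione
Conditions: TFA, CH2Cl2, rt
Reagents that add atoms: none
Why: Acid-mediated cleavage of the tert-butyl ester with δ-lactonisation (six-membered ring) gives the cyclic β-keto lactone, and because the C–O bond at the stereocentre is not broken the (R) configuration is retained as ring C6.

Step 10
Reactants: 12 (4S,8R,9R,10S)-8-(tert-butoxycarbonyl)-4,10-dimethyl-9-[(triethylsilyl)oxy]dodecanoic acid; 15 (6R)-6-methyldihydro-2H-pyran-2,4(3H)-dione (1.2 equiv)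
Product: 17 tert-butyl (2R,6S)-9-[(6R)-4-hydroxy-6-methyl-2-oxo-5,6-dihydro-2H-pyran-3-yl]-6-methyl-2-{(1R,2S)-2-methyl-1-[(triethylsilyl)oxy]butyl}-9-oxononanoate, via enol ester 16 (not isolated)
Conditions: DCC (1.2 equiv), DMAP (1.1 equiv), CH2Cl2, 0 °C to rt, then 40 °C; cold 5% aq. citric acid wash
Reagents that add atoms: none
Why: DCC converts the free C1 carboxyl of 12 into an O-acylisourea that DMAP turns into an acylpyridinium ion, which first acylates the enol oxygen at ring C4 of 15 to give enol ester 16. DMAP then re-attacks 16 to regenerate the acylpyridinium/pyrandione enolate ion pair, which recombines at carbon C3 (1,3 O-to-C acyl shift) and so forms the chain C1–ring C3 bond; deprotonation of the far more acidic, internally hydrogen-bonded tricarbonyl product by DMAP makes it the thermodynamic sink. The closest known reaction type is the carbodiimide/DMAP (Steglich-type) acylation of cyclic 1,3-dicarbonyl compounds with Fries-type O-to-C acyl migration, as used for 3-acyl-4-hydroxypyranones and 3-acyltetramic acids. No ring is closed and no stereocentre is formed. The step needs C- over O-acylation, secured by the reversibility of O-acylation under DMAP and the irreversible salt formation of the C-acyl product, and activation of only one carboxyl, secured because the other is a tert-butyl ester and the C9 hydroxyl is silylated. The stereocentres at ring C6 and chain C8 should not be epimerised by DMAP at these temperatures.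

Step 11
Reactants: 17 tert-butyl (2R,6S)-9-[(6R)-4-hydroxy-6-methyl-2-oxo-5,6-dihydro-2H-pyran-3-yl]-6-methyl-2-{(1R,2S)-2-methyl-1-[(triethylsilyl)oxy]butyl}-9-oxononanoate
Product: 18 (2R,6S)-2-[(1R,2S)-1-hydroxy-2-methylbutyl]-9-[(6R)-4-hydroxy-6-methyl-2-oxo-5,6-dihydro-2H-pyran-3-yl]-6-methyl-9-oxononanoic acid
Conditions: TFA/CH2Cl2/H2O (10:10:1), 0 °C to rt
Reagents that add atoms: none
Why: Acidolysis removes both protecting groups in one operation, the tert-butyl ester by loss of the tert-butyl cation as 2-methylpropene and the triethylsilyl ether by acid-catalysed hydrolysis, under conditions that the dihydropyranone ring already tolerated in step 9, and no stereocentre is touched.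

Compound list
1 | (S)-2-methylbutanoic acid | CC[C@H](C)C(=O)O | starting material
2 | (S)-5-(1-hydroxy-2-methylbutylidene)-2,2-dimethyl-1,3-dioxane-4,6-dione (acyl Meldrum's acid) | CC[C@H](C)C(O)=C1C(=O)OC(C)(C)OC1=O | intermediate
3 | tert-butyl (4S)-4-methyl-3-oxohexanoate | CC[C@H](C)C(=O)CC(=O)OC(C)(C)C | intermediate
4 | tert-butyl (3S,4S)-3-hydroxy-4-methylhexanoate | CC[C@H](C)[C@@H](O)CC(=O)OC(C)(C)C | intermediate
5 | tert-butyl (2R,3R,4S)-2-allyl-3-hydroxy-4-methylhexanoate | CC[C@H](C)[C@@H](O)[C@@H](CC=C)C(=O)OC(C)(C)C | intermediate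
6 | tert-butyl (2R,3R,4S)-2-allyl-4-methyl-3-[(triethylsilyl)oxy]hexanoate | CC[C@H](C)[C@@H](O[Si](CC)(CC)CC)[C@@H](CC=C)C(=O)OC(C)(C)C | intermediate
7 | (R)-β-citronellene, (3R)-3,7-dimethylocta-1,6-diene | C=C[C@H](C)CCC=C(C)C | starting material
8 | 2,2-dimethyl-3-[(3R)-3-methylpent-4-en-1-yl]oxirane (both oxirane epimers) | C=C[C@H](C)CCC1OC1(C)C | intermediate
9 | (R)-4-methylhex-5-enal | C=C[C@H](C)CCC=O | intermediate
10 | (R)-4-methylhex-5-enoic acid | C=C[C@H](C)CCC(=O)O | intermediate
11 | (4R,8R,9R,10S)-8-(tert-butoxycarbonyl)-4,10-dimethyl-9-[(triethylsilyl)oxy]dodec-5-enoic acid (E/Z mixture) | CC[C@H](C)[C@@H](O[Si](CC)(CC)CC)[C@@H](CC=C[C@H](C)CCC(=O)O)C(=O)OC(C)(C)C | intermediate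
12 | (4S,8R,9R,10S)-8-(tert-butoxycarbonyl)-4,10-dimethyl-9-[(triethylsilyl)oxy]dodecanoic acid | CC[C@H](C)[C@@H](O[Si](CC)(CC)CC)[C@@H](CCC[C@H](C)CCC(=O)O)C(=O)OC(C)(C)C | intermediate
13 | ethyl (R)-3-hydroxybutanoate | C[C@@H](O)CC(=O)OCC | starting material
14 | tert-butyl (5R)-5-hydroxy-3-oxohexanoate | C[C@@H](O)CC(=O)CC(=O)OC(C)(C)C | intermediate
15 | (6R)-6-methyldihydro-2H-pyran-2,4(3H)-dione (enol form: (6R)-4-hydroxy-6-methyl-5,6-dihydro-2H-pyran-2-one) | C[C@@H]1CC(=O)CC(=O)O1 | intermediate
16 | 1-tert-butyl 9-[(6R)-6-methyl-2-oxo-5,6-dihydro-2H-pyran-4-yl] (2R,6S)-6-methyl-2-{(1R,2S)-2-methyl-1-[(triethylsilyl)oxy]butyl}nonanedioate | CC[C@H](C)[C@@H](O[Si](CC)(CC)CC)[C@@H](CCC[C@H](C)CCC(=O)OC1=CC(=O)O[C@H](C)C1)C(=O)OC(C)(C)C | intermediate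
17 | tert-butyl (2R,6S)-9-[(6R)-4-hydroxy-6-methyl-2-oxo-5,6-dihydro-2H-pyran-3-yl]-6-methyl-2-{(1R,2S)-2-methyl-1-[(triethylsilyl)oxy]butyl}-9-oxononanoate | CC[C@H](C)[C@@H](O[Si](CC)(CC)CC)[C@@H](CCC[C@H](C)CCC(=O)C1=C(O)C[C@@H](C)OC1=O)C(=O)OC(C)(C)C | intermediate
18 | (2R,6S)-2-[(1R,2S)-1-hydroxy-2-methylbutyl]-9-[(6R)-4-hydroxy-6-methyl-2-oxo-5,6-dihydro-2H-pyran-3-yl]-6-methyl-9-oxononanoic acid | CC[C@H](C)[C@@H](O)[C@@H](CCC[C@H](C)CCC(=O)C1=C(O)C[C@@H](C)OC1=O)C(=O)O | target

Total step count: 11. Longest linear sequence: 7 steps (steps 1, 2, 3, 4, 7, 10, 11).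

Steps most likely to fail

1. Step 7 (cross-metathesis/hydrogenation). Homodimerisation of either partner may outcompete the cross-coupling, or metal-hydride-mediated migration of the new double bond into the allylic position may erode the configuration at chain C4. The fallback leaves the route at 6 and 10 and returns at 12. Ozonolysis of 6 (O3, CH2Cl2, −78 °C; PPh3) should give the aldehyde tert-butyl (2R,3R,4S)-4-methyl-2-(2-oxoethyl)-3-[(triethylsilyl)oxy]hexanoate F1. Ozonolysis of 10 with NaBH4 work-up and acidification should give the lactone (5R)-5-methyltetrahydro-2H-pyran-2-one F2, which PPh3·HBr (neat, 150 °C) should open to the phosphonium salt [(2R)-4-carboxy-2-methylbutyl]triphenylphosphonium bromide F3. Wittig reaction of the ylide from F3 (NaN(SiMe3)2, 2 equiv, THF, −78 °C to rt) with F1 should give 11 as its (Z)-isomer. Diimide reduction (TsNHNH2, NaOAc, THF/H2O, reflux), which cannot move the double bond, then leads to 12.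

2. Step 10 (key acylation). The acyl group may stall on oxygen (enol ester 16 failing to rearrange), or the O-acylisourea may rearrange to an unreactive N-acylurea before it is intercepted. The fallback leaves the route at 12 and 14 and returns at 17; it forms the same bond on the open-chain keto ester and closes the ring afterwards. Silylation of 14 (TESCl, imidazole, CH2Cl2) should give tert-butyl (5R)-3-oxo-5-[(triethylsilyl)oxy]hexanoate F4. Treatment of 12 with 1-chloro-N,N,2-trimethylprop-1-en-1-amine (CH2Cl2, 0 °C to rt) should give the acid chloride tert-butyl (2R,6S)-9-chloro-6-methyl-2-{(1R,2S)-2-methyl-1-[(triethylsilyl)oxy]butyl}-9-oxononanoate F5. C-Acylation of the magnesium chelate of F4 (MgCl2, pyridine, CH2Cl2, 0 °C) with F5 should give the tricarbonyl ester tert-butyl (2R,6S,13R)-10-(tert-butoxycarbonyl)-6-methyl-2-{(1R,2S)-2-methyl-1-[(triethylsilyl)oxy]butyl}-9,11-dioxo-13-[(triethylsilyl)oxy]tetradecanoate F6. Mild acid (AcOH/THF/H2O, 0 °C to rt) should cleave only the unhindered silyl ether, giving tert-butyl (2R,6S,13R)-10-(tert-butoxycarbonyl)-13-hydroxy-6-methyl-2-{(1R,2S)-2-methyl-1-[(triethylsilyl)oxy]butyl}-9,11-dioxotetradecanoate F7. Heating F7 in toluene at 100 °C should expel tert-butanol from the β-keto tert-butyl ester through an acylketene that the C13 hydroxyl traps, closing the lactone to 17.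

3. Step 3 (dianion allylation). Alkylation of the hindered alkoxide–enolate aggregate may be sluggish, with retro-aldol cleavage or proton transfer on warming. The fallback leaves the route at 4 and returns at 5; it delivers the allyl group intramolecularly. TFA in CH2Cl2 should convert 4 into (3S,4S)-3-hydroxy-4-methylhexanoic acid F8. Allyl bromide and Cs2CO3 in DMF should give allyl (3S,4S)-3-hydroxy-4-methylhexanoate F9. With LiN(iPr)2 (2.2 equiv, THF, −78 °C to rt) the chelated alkoxide–enolate of F9 should undergo the dianionic Ireland–Claisen rearrangement, the allyl group migrating to the enolate face anti to the sec-butyl-bearing substituent, to give (2R,3R,4S)-2-allyl-3-hydroxy-4-methylhexanoic acid F10. O-tert-Butyl-N,N′-diisopropylisourea in CH2Cl2 then esterifies the carboxyl selectively to give 5.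

Further compounds
F1 | step 7 | tert-butyl (2R,3R,4S)-4-methyl-2-(2-oxoethyl)-3-[(triethylsilyl)oxy]hexanoate | CC[C@H](C)[C@@H](O[Si](CC)(CC)CC)[C@@H](CC=O)C(=O)OC(C)(C)C
F2 | step 7 | (5R)-5-methyltetrahydro-2H-pyran-2-one | C[C@@H]1CCC(=O)OC1
F3 | step 7 | [(2R)-4-carboxy-2-methylbutyl]triphenylphosphonium bromide | OC(=O)CC[C@@H](C)C[P+](c1ccccc1)(c1ccccc1)c1ccccc1.[Br-]
F4 | step 10 | tert-butyl (5R)-3-oxo-5-[(triethylsilyl)oxy]hexanoate | C[C@@H](O[Si](CC)(CC)CC)CC(=O)CC(=O)OC(C)(C)C
F5 | step 10 | tert-butyl (2R,6S)-9-chloro-6-methyl-2-{(1R,2S)-2-methyl-1-[(triethylsilyl)oxy]butyl}-9-oxononanoate | CC[C@H](C)[C@@H](O[Si](CC)(CC)CC)[C@@H](CCC[C@H](C)CCC(=O)Cl)C(=O)OC(C)(C)C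
F6 | step 10 | tert-butyl (2R,6S,13R)-10-(tert-butoxycarbonyl)-6-methyl-2-{(1R,2S)-2-methyl-1-[(triethylsilyl)oxy]butyl}-9,11-dioxo-13-[(triethylsilyl)oxy]tetradecanoate (C10 unassigned, enolised) | CC[C@H](C)[C@@H](O[Si](CC)(CC)CC)[C@@H](CCC[C@H](C)CCC(=O)C(C(=O)OC(C)(C)C)C(=O)C[C@@H](C)O[Si](CC)(CC)CC)C(=O)OC(C)(C)C
F7 | step 10 | tert-butyl (2R,6S,13R)-10-(tert-butoxycarbonyl)-13-hydroxy-6-methyl-2-{(1R,2S)-2-methyl-1-[(triethylsilyl)oxy]butyl}-9,11-dioxotetradecanoate (C10 unassigned, enolised) | CC[C@H](C)[C@@H](O[Si](CC)(CC)CC)[C@@H](CCC[C@H](C)CCC(=O)C(C(=O)OC(C)(C)C)C(=O)C[C@@H](C)O)C(=O)OC(C)(C)C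
F8 | step 3 | (3S,4S)-3-hydroxy-4-methylhexanoic acid | CC[C@H](C)[C@@H](O)CC(=O)O
F9 | step 3 | allyl (3S,4S)-3-hydroxy-4-methylhexanoate | CC[C@H](C)[C@@H](O)CC(=O)OCC=C
F10 | step 3 | (2R,3R,4S)-2-allyl-3-hydroxy-4-methylhexanoic acid | CC[C@H](C)[C@@H](O)[C@@H](CC=C)C(=O)O
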